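**Plan**

- Retrosynthesis: remove the two acyl groups on O8 and O9; cut C7–C8, which opens the ten-membered ring to a C8 aldehyde and a 3-(bromomethyl)butenolide; cut the butenolide (C7=C11 by metathesis, C6–O ester, C6–C7 vinyl addition); cut C1=C10 (aldol, then dehydration).
- Enabling feature: the exocyclic C11=C13 methylene on the lactone ring (O–C6–C7–C11–C12), next to the oxygen-bearing C8, is the retron of an SE2′ allylation of a C8 aldehyde by a C13–C11=C7 allyl unit held inside a butenolide.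
- Forward: C1–C6 (Z C4=C5) comes from neryl acetate and C8–C10/C14 from a malic-acid-derived dioxolane ester; aldol–dehydration joins them, acylation and metathesis build the butenolide, chromium-mediated allylation closes the ten-membered ring with the lactone already in place, and the two esters go on last.
- Stereochemistry: C9 from L-malic acid; C6 by ligand-controlled vinylzinc addition; C7 from C6 in the ring closure; C8 reset by oxidation and peripheral Felkin-type hydride delivery; the acyl groups by Sharpless epoxidation and an Evans syn-aldol; alkene geometry from nerol (Z) and E1cB elimination (E).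

Key step: step 18

Remark: positions in the text follow germacranolide numbering (ring C1–C10, lactone O–C6–C7–C11–C12, C13 exocyclic methylene, C14 ester carbon, C15 methyl; α is the face of H-7), and ester 14 is assumed to be purchasable (otherwise two steps from dimethyl L-malate).

**Acyl group for O8**

Step 1
Reactants: 1 (E)-2-methylbut-2-en-1-ol
Product: 2 [(2R,3R)-2,3-dimethyloxiran-2-yl]methanol
Conditions: Ti(OiPr)4 (10 mol %), diethyl D-(−)-tartrate (12 mol %), tBuOOH, 4 Å sieves, CH2Cl2, −20 °C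
Reagents that add atoms: tert-butyl hydroperoxide, CC(C)(C)OO
Why: Sharpless asymmetric epoxidation of an (E)-allylic alcohol; with D-(−)-tartrate the oxygen is delivered to the alkene face that gives the (2R,3R)-epoxy alcohol, which fixes both stereocentres of the C8 acyl group.

Step 2
Reactants: 2 [(2R,3R)-2,3-dimethyloxiran-2-yl]methanol
Product: 3 (2S,3R)-2,3-dimethyloxirane-2-carboxylic acid
Conditions: RuCl3·xH2O (2 mol %), NaIO4, CCl4/MeCN/H2O, 25 °C
Reagents that add atoms: water, O (carboxyl oxygen by way of the aldehyde hydrate)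
Why: RuO4-type oxidation takes the primary alcohol to the acid and leaves the epoxide and both stereocentres untouched (the descriptor at C2 changes from R to S only because the CIP priorities change).

**Acyl group for O9**

Step 3
Reactants: 4 (R)-4-benzyl-3-propanoyl-1,3-oxazolidin-2-one, 5 acetaldehyde
Product: 7 (R)-4-benzyl-3-[(2R,3S)-3-hydroxy-2-methylbutanoyl]-1,3-oxazolidin-2-one, via boron enolate 6 (not isolated)
Conditions: Bu2BOTf, iPr2NEt, CH2Cl2, 0 °C; 5, −78 → 0 °C; pH 7 buffer, MeOH, H2O2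
Reagents that add atoms: dibutylboron triflate, CCCCB(CCCC)OS(=O)(=O)C(F)(F)F (boron only in intermediate 6)
Why: Evans syn-aldol reaction: the Z boron enolate reacts through a Zimmerman–Traxler chair on the face away from the benzyl group of the (R)-auxiliary, which sets the (2R,3S) syn pair.

Step 4
Reactants: 7 (R)-4-benzyl-3-[(2R,3S)-3-hydroxy-2-methylbutanoyl]-1,3-oxazolidin-2-one
Product: 8 (R)-4-benzyl-3-[(2R,3S)-2-methyl-3-(triethylsilyloxy)butanoyl]-1,3-oxazolidin-2-one
Conditions: Et3SiCl, imidazole, DMF, 0 → 25 °C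
Reagents that add atoms: chlorotriethylsilane, CC[Si](Cl)(CC)CC
Why: Silylation of the secondary alcohol (silyl chloride/imidazole) protects the hydroxyl for the later esterification without touching the stereocentres.

Step 5
Reactants: 8 (R)-4-benzyl-3-[(2R,3S)-2-methyl-3-(triethylsilyloxy)butanoyl]-1,3-oxazolidin-2-one
Product: 10 (2R,3S)-2-methyl-3-(triethylsilyloxy)butanoic acid, via peroxy acid 9 (not isolated)
Conditions: LiOH, H2O2, THF/H2O, 0 °C; Na2SO3; dilute HCl to pH 4, 0 °C
Reagents that add atoms: hydrogen peroxide, OO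
Why: Hydroperoxide cleaves the imide at the exocyclic carbonyl without epimerising C2, and sulfite reduces the peroxy acid to the acid (Evans auxiliary removal).

**Main line**

Step 6
Reactants: 11 neryl acetate [(2Z)-3,7-dimethylocta-2,6-dien-1-yl acetate]
Product: 12 (2Z)-5-(3,3-dimethyloxiran-2-yl)-3-methylpent-2-en-1-yl acetate (racemic at the oxirane)
Conditions: mCPBA (1.0 equiv), NaHCO3, CH2Cl2, 0 °C
Reagents that add atoms: 3-chloroperoxybenzoic acid, OOC(=O)c1cccc(Cl)c1
Why: Prilezhaev epoxidation is regioselective for the remote, more electron-rich trisubstituted alkene because the other one is deactivated by the allylic acetoxy group; the new centre is lost in step 7.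

Step 7
Reactants: 12 (2Z)-5-(3,3-dimethyloxiran-2-yl)-3-methylpent-2-en-1-yl acetate
Product: 13 (2Z)-3-methyl-6-oxohex-2-en-1-yl acetate
Conditions: H5IO6, THF/Et2O (wet), 0 °C
Reagents that add atoms: none
Why: Periodic acid hydrolyses the epoxide to the diol and cleaves it in the same flask (Malaprade-type glycol cleavage), which leaves the Z alkene and the acetate intact.

Step 8
Reactants: 14 methyl [(4S)-2,2-dimethyl-1,3-dioxolan-4-yl]acetate, 13 (2Z)-3-methyl-6-oxohex-2-en-1-yl acetate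
Product: 16 methyl (6Z)-8-acetoxy-2-[(4S)-2,2-dimethyl-1,3-dioxolan-4-yl]-3-hydroxy-6-methyloct-6-enoate (mixture at C2 and C3), via lithium enolate 15 (not isolated)
Conditions: LiN(iPr)2, THF, −78 °C; 13, −78 °C; aq. NH4Cl
Reagents that add atoms: lithium diisopropylamide, [Li]N(C(C)C)C(C)C (lithium only in intermediate 15)
Why: Lithium ester enolate aldol addition at −78 °C, where β-elimination of the dioxolane oxygen is slow; the two new stereocentres are removed in step 9 and need no control.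

Step 9
Reactants: 16 methyl (6Z)-8-acetoxy-2-[(4S)-2,2-dimethyl-1,3-dioxolan-4-yl]-3-hydroxy-6-methyloct-6-enoate
Product: 18 methyl (2E,6Z)-8-acetoxy-2-[(4S)-2,2-dimethyl-1,3-dioxolan-4-yl]-6-methylocta-2,6-dienoate, via mesylate 17 (not isolated)
Conditions: MsCl, Et3N, CH2Cl2, 0 °C; DBU, 0 → 25 °C
Reagents that add atoms: methanesulfonyl chloride, CS(=O)(=O)Cl (only in intermediate 17)
Why: Mesylation followed by base-induced E1cB elimination gives the conjugated ester, and the thermodynamically preferred geometry has the chain trans to CO2Me (E, the ring-cis arrangement of C2 and C9 needed later).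

Step 10
Reactants: 18 methyl (2E,6Z)-8-acetoxy-2-[(4S)-2,2-dimethyl-1,3-dioxolan-4-yl]-6-methylocta-2,6-dienoate
Product: 19 methyl (2E,6Z)-2-[(4S)-2,2-dimethyl-1,3-dioxolan-4-yl]-8-hydroxy-6-methylocta-2,6-dienoate
Conditions: K2CO3 (cat.), MeOH, 0 °C
Reagents that add atoms: none
Why: Base-catalysed transesterification with methanol removes the primary allylic acetate; the methyl ester is unchanged by methanolysis and the acetonide is stable to base.

Step 11
Reactants: 19 methyl (2E,6Z)-2-[(4S)-2,2-dimethyl-1,3-dioxolan-4-yl]-8-hydroxy-6-methylocta-2,6-dienoate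
Product: 20 methyl (2E,6Z)-2-[(4S)-2,2-dimethyl-1,3-dioxolan-4-yl]-6-methyl-8-oxoocta-2,6-dienoate
Conditions: MnO2, CH2Cl2, 25 °C
Reagents that add atoms: none
Why: MnO2 oxidises allylic alcohols selectively under neutral heterogeneous conditions, which should keep the Z geometry of the enal.

Step 12
Reactants: 20 methyl (2E,6Z)-2-[(4S)-2,2-dimethyl-1,3-dioxolan-4-yl]-6-methyl-8-oxoocta-2,6-dienoate
Product: 21 methyl (2E,6Z,8S)-2-[(4S)-2,2-dimethyl-1,3-dioxolan-4-yl]-8-hydroxy-6-methyldeca-2,6,9-trienoate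
Conditions: Zn(CH=CH2)2, (2S)-(−)-3-exo-morpholinoisoborneol (10 mol %), toluene, −20 °C; aq. NH4Cl
Reagents that add atoms: divinylzinc, C=C[Zn]C=C
Why: Amino-alcohol-catalysed 1,2-addition of a vinylzinc reagent; with this ligand the vinyl group is expected on the Si face of the aldehyde, which gives the S carbinol of 21 (germacrane C6, R after lactone formation), and the weakly Lewis acidic medium should not isomerise the Z enal.

Step 13
Reactants: 21 methyl (2E,6Z,8S)-2-[(4S)-2,2-dimethyl-1,3-dioxolan-4-yl]-8-hydroxy-6-methyldeca-2,6,9-trienoate, 22 2-(bromomethyl)prop-2-enoic acid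
Product: 23 methyl (2E,6Z,8S)-8-{[2-(bromomethyl)prop-2-enoyl]oxy}-2-[(4S)-2,2-dimethyl-1,3-dioxolan-4-yl]-6-methyldeca-2,6,9-trienoate
Conditions: DCC, DMAP (5 mol %), CH2Cl2, −10 °C
Reagents that add atoms: none
Why: Steglich esterification (carbodiimide/DMAP) of the secondary alcohol; low temperature and a catalytic amount of DMAP limit attack of the amine on the allylic bromide, and the carbinol centre is not touched.

Step 14
Reactants: 23 methyl (2E,6Z,8S)-8-{[2-(bromomethyl)prop-2-enoyl]oxy}-2-[(4S)-2,2-dimethyl-1,3-dioxolan-4-yl]-6-methyldeca-2,6,9-trienoate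
Product: 24 methyl (2E,6Z)-7-[(2R)-4-(bromomethyl)-5-oxo-2,5-dihydrofuran-2-yl]-2-[(4S)-2,2-dimethyl-1,3-dioxolan-4-yl]-6-methylhepta-2,6-dienoate
Conditions: RuCl2(H2IMes)(PCy3)(=CHPh), the second-generation Grubbs catalyst (5 mol %), toluene, 80 °C, 5 mM
Reagents that add atoms: none
Why: Ring-closing metathesis between the monosubstituted vinyl group and the 1,1-disubstituted acrylate closes the five-membered butenolide with loss of ethylene, while the trisubstituted alkenes are too hindered to take part.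

Step 15
Reactants: 24 methyl (2E,6Z)-7-[(2R)-4-(bromomethyl)-5-oxo-2,5-dihydrofuran-2-yl]-2-[(4S)-2,2-dimethyl-1,3-dioxolan-4-yl]-6-methylhepta-2,6-dienoate
Product: 25 methyl (2E,6Z)-7-[(2R)-4-(bromomethyl)-5-oxo-2,5-dihydrofuran-2-yl]-2-[(1S)-1,2-dihydroxyethyl]-6-methylhepta-2,6-dienoate
Conditions: AcOH/H2O (4:1), 30 °C
Reagents that add atoms: none
Why: Acid-catalysed hydrolysis of the isopropylidene acetal; lactone, enoate and allylic bromide are stable to aqueous acetic acid.

Step 16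
Reactants: 25 methyl (2E,6Z)-7-[(2R)-4-(bromomethyl)-5-oxo-2,5-dihydrofuran-2-yl]-2-[(1S)-1,2-dihydroxyethyl]-6-methylhepta-2,6-dienoate
Product: 26 methyl (2E,6Z)-2-[(1S)-1,2-bis(triethylsilyloxy)ethyl]-7-[(2R)-4-(bromomethyl)-5-oxo-2,5-dihydrofuran-2-yl]-6-methylhepta-2,6-dienoate
Conditions: Et3SiOTf (2.3 equiv), 2,6-lutidine, CH2Cl2, −78 °C
Reagents that add atoms: triethylsilyl triflate, CC[Si](CC)(CC)OS(=O)(=O)C(F)(F)F
Why: Silyl triflate with a hindered pyridine base silylates both hydroxyls at −78 °C faster than it can enolise the butenolide or alkylate the base.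

Step 17
Reactants: 26 methyl (2E,6Z)-2-[(1S)-1,2-bis(triethylsilyloxy)ethyl]-7-[(2R)-4-(bromomethyl)-5-oxo-2,5-dihydrofuran-2-yl]-6-methylhepta-2,6-dienoate
Product: 28 methyl (2E,6Z)-7-[(2R)-4-(bromomethyl)-5-oxo-2,5-dihydrofuran-2-yl]-6-methyl-2-[(1S)-2-oxo-1-(triethylsilyloxy)ethyl]hepta-2,6-dienoate, via primary alcohol 27 (not isolated)
Conditions: (COCl)2, DMSO, CH2Cl2, −78 → −40 °C; Et3N, −78 → −20 °C
Reagents that add atoms: none
Why: Under Swern conditions a primary triethylsilyl ether is cleaved and oxidised in the same flask while the secondary silyl ether stays, and the low temperature avoids epimerisation of the α-silyloxy aldehyde.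

Step 18
Reactants: 28 methyl (2E,6Z)-7-[(2R)-4-(bromomethyl)-5-oxo-2,5-dihydrofuran-2-yl]-6-methyl-2-[(1S)-2-oxo-1-(triethylsilyloxy)ethyl]hepta-2,6-dienoate
Product: 30 methyl (1(10)E,4Z,6R,7R,8R,9S)-8α-hydroxy-12-oxo-9α-(triethylsilyloxy)-6α,12-epoxygermacra-1(10),4,11(13)-trien-14-oate (the 8α-hydroxy 6α,12-olide), via allylchromium 29 (not isolated)
Conditions: CrCl2 (8 equiv), THF, 25 °C, 28 added slowly to a final 2 mM; aq. NH4Cl
Reagents that add atoms: chromium dichloride, Cl[Cr]Cl (chromium and chlorine only in intermediate 29)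
Why: Divalent chromium (CrCl2) inserts into the allylic C13–Br bond and the allylchromium 29 adds through its γ-carbon C7 to the aldehyde carbon C8 in a six-membered chair (Zimmerman–Traxler) transition state, the double bond moving to the exocyclic C11=C13 position (SE2′), so that the ring, the lactone methylene and the C7–C8 bond arise in one event. The closest known reaction type is the Nozaki–Hiyama allylation, which is used intramolecularly for ten-membered germacranolide rings and intermolecularly with 3-(bromomethyl)furan-2(5H)-ones. The ten-membered carbocycle closes in the 10-exo-trig mode at the aldehyde carbon, the carbonyl oxygen staying outside the ring as the C8 alkoxide. C7 is controlled by C6: the aldehyde has to reach C7 on the butenolide face opposite to the C5 substituent, which gives the trans-fused lactone (H-6 β, H-7 α). At C8 the chair places the chromium-bound oxygen next to C13 and C9 in the equatorial position, and Felkin–Anh induction from the C9 silyl ether points the same way, so the 8α-alcohol is expected; this centre is not relied on, because it is erased in step 19 and set in step 20. The step therefore needs only the facial selectivity at C7, secured by the C6 stereocentre, and chemoselectivity, secured because CrCl2 leaves the enoate and the lactone untouched and because the C6–O bond, lying in the plane of the butenolide, cannot align with the allyl π-system for 1,4-elimination.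

Step 19
Reactants: 30 the 8α-hydroxy 6α,12-olide
Product: 31 methyl (1(10)E,4Z,6R,7S,9S)-8,12-dioxo-9α-(triethylsilyloxy)-6α,12-epoxygermacra-1(10),4,11(13)-trien-14-oate (the 8-ketone)
Conditions: Dess–Martin periodinane, NaHCO3, CH2Cl2, 0 °C
Reagents that add atoms: none
Why: Dess–Martin oxidation under buffered, non-basic conditions gives the β,γ-unsaturated ketone without moving the exocyclic double bond into conjugation; either C8 epimer of 30 gives the same ketone.

Step 20
Reactants: 31 the 8-ketone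
Product: 32 methyl (1(10)E,4Z,6R,7R,8S,9S)-8β-hydroxy-12-oxo-9α-(triethylsilyloxy)-6α,12-epoxygermacra-1(10),4,11(13)-trien-14-oate (the 8β-alcohol)
Conditions: NaBH4, CeCl3·7H2O, MeOH/THF, −78 °C
Reagents that add atoms: none
Why: Luche reduction is 1,2-selective and faster than conjugate reduction of the methylene lactone; hydride should arrive from the open periphery of the ten-membered ring, on the side of H-7 and antiperiplanar to the C9–OSiEt3 bond (polar Felkin–Anh), which puts the hydroxyl on the β face (8S).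

Step 21
Reactants: 32 the 8β-alcohol, 3 (2S,3R)-2,3-dimethyloxirane-2-carboxylic acid
Product: 34 methyl (1(10)E,4Z,6R,7S,8S,9S)-8β-{[(2S,3R)-2,3-dimethyloxiran-2-yl]carbonyloxy}-12-oxo-9α-(triethylsilyloxy)-6α,12-epoxygermacra-1(10),4,11(13)-trien-14-oate, via mixed anhydride 33 (not isolated)
Conditions: 3, 2,4,6-trichlorobenzoyl chloride, Et3N, THF, 25 °C; 32, DMAP, toluene, 25 °C
Reagents that add atoms: 2,4,6-trichlorobenzoyl chloride, O=C(Cl)c1c(Cl)cc(Cl)cc1Cl (only in intermediate 33)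
Why: Yamaguchi esterification acylates hindered secondary alcohols; the acid has no α-hydrogen, so its epoxide stereocentres cannot epimerise.

Step 22
Reactants: 34 the 8β-epoxy ester 9α-silyl ether
Product: 35 methyl (1(10)E,4Z,6R,7S,8S,9S)-8β-{[(2S,3R)-2,3-dimethyloxiran-2-yl]carbonyloxy}-9α-hydroxy-12-oxo-6α,12-epoxygermacra-1(10),4,11(13)-trien-14-oate
Conditions: PPTS, MeOH/CH2Cl2 (1:1), 0 → 25 °C
Reagents that add atoms: none
Why: Mild acid-catalysed methanolysis removes the secondary triethylsilyl ether, conditions under which the epoxy ester and the lactone are stable and acyl migration from O8 to O9 is not promoted.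

Step 23
Reactants: 35 the 9α-alcohol, 10 (2R,3S)-2-methyl-3-(triethylsilyloxy)butanoic acid
Product: 37 methyl (1(10)E,4Z,6R,7S,8S,9S)-8β-{[(2S,3R)-2,3-dimethyloxiran-2-yl]carbonyloxy}-9α-{[(2R,3S)-2-methyl-3-(triethylsilyloxy)butanoyl]oxy}-12-oxo-6α,12-epoxygermacra-1(10),4,11(13)-trien-14-oate, via mixed anhydride 36 (not isolated)
Conditions: 10, 2,4,6-trichlorobenzoyl chloride, Et3N, THF, 0 °C; 35, DMAP, toluene, 0 → 25 °C
Reagents that add atoms: 2,4,6-trichlorobenzoyl chloride, O=C(Cl)c1c(Cl)cc(Cl)cc1Cl (only in intermediate 36)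
Why: Yamaguchi esterification of the C9 hydroxyl; activation as the mixed anhydride at low temperature should not epimerise C2 of the acyl group.

Step 24
Reactants: 37 the silyl-protected diester
Product: 38 CNP0135583.2
Conditions: PPTS, MeOH, 25 °C
Reagents that add atoms: none
Why: Acid-catalysed methanolysis of the last silyl ether under the conditions of step 22 liberates the side-chain hydroxyl and leaves the epoxide, the lactone, the ester groups and all stereocentres unchanged.

**Compound list**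

1 | (E)-2-methylbut-2-en-1-ol | C/C=C(\C)CO | starting material
2 | [(2R,3R)-2,3-dimethyloxiran-2-yl]methanol | OC[C@@]1(C)O[C@@H]1C | intermediate
3 | (2S,3R)-2,3-dimethyloxirane-2-carboxylic acid | OC(=O)[C@@]1(C)O[C@@H]1C | intermediate
4 | (R)-4-benzyl-3-propanoyl-1,3-oxazolidin-2-one | CCC(=O)N1[C@H](Cc2ccccc2)COC1=O | starting material
5 | acetaldehyde | CC=O | starting material
6 | dibutylboron Z enolate of 4 (not isolated) | C/C=C(\OB(CCCC)CCCC)N1[C@H](Cc2ccccc2)COC1=O | intermediate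
7 | (R)-4-benzyl-3-[(2R,3S)-3-hydroxy-2-methylbutanoyl]-1,3-oxazolidin-2-one | O=C([C@H](C)[C@H](C)O)N1[C@H](Cc2ccccc2)COC1=O | intermediate
8 | (R)-4-benzyl-3-[(2R,3S)-2-methyl-3-(triethylsilyloxy)butanoyl]-1,3-oxazolidin-2-one | O=C([C@H](C)[C@H](C)O[Si](CC)(CC)CC)N1[C@H](Cc2ccccc2)COC1=O | intermediate
9 | (2R,3S)-2-methyl-3-(triethylsilyloxy)butaneperoxoic acid (not isolated) | OOC(=O)[C@H](C)[C@H](C)O[Si](CC)(CC)CC | intermediate
10 | (2R,3S)-2-methyl-3-(triethylsilyloxy)butanoic acid | OC(=O)[C@H](C)[C@H](C)O[Si](CC)(CC)CC | intermediate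
11 | neryl acetate, (2Z)-3,7-dimethylocta-2,6-dien-1-yl acetate | CC(C)=CCC/C(C)=C\COC(C)=O | starting material
12 | (2Z)-5-(3,3-dimethyloxiran-2-yl)-3-methylpent-2-en-1-yl acetate (racemic at the oxirane) | CC1(C)OC1CC/C(C)=C\COC(C)=O | intermediate
13 | (2Z)-3-methyl-6-oxohex-2-en-1-yl acetate | O=CCC/C(C)=C\COC(C)=O | intermediate
14 | methyl [(4S)-2,2-dimethyl-1,3-dioxolan-4-yl]acetate | COC(=O)C[C@H]1COC(C)(C)O1 | starting material
15 | lithium enolate of 14 (not isolated) | COC(O[Li])=C[C@H]1COC(C)(C)O1 | intermediate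
16 | methyl (6Z)-8-acetoxy-2-[(4S)-2,2-dimethyl-1,3-dioxolan-4-yl]-3-hydroxy-6-methyloct-6-enoate (mixture at C2 and C3) | COC(=O)C([C@H]1COC(C)(C)O1)C(O)CC/C(C)=C\COC(C)=O | intermediate
17 | 3-methanesulfonate of 16 (not isolated) | COC(=O)C([C@H]1COC(C)(C)O1)C(OS(C)(=O)=O)CC/C(C)=C\COC(C)=O | intermediate
18 | methyl (2E,6Z)-8-acetoxy-2-[(4S)-2,2-dimethyl-1,3-dioxolan-4-yl]-6-methylocta-2,6-dienoate | CC(=O)OC/C=C(/C)CC/C=C(/C(=O)OC)[C@H]1COC(C)(C)O1 | intermediate
19 | methyl (2E,6Z)-2-[(4S)-2,2-dimethyl-1,3-dioxolan-4-yl]-8-hydroxy-6-methylocta-2,6-dienoate | OC/C=C(/C)CC/C=C(/C(=O)OC)[C@H]1COC(C)(C)O1 | intermediate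
20 | methyl (2E,6Z)-2-[(4S)-2,2-dimethyl-1,3-dioxolan-4-yl]-6-methyl-8-oxoocta-2,6-dienoate | O=C/C=C(/C)CC/C=C(/C(=O)OC)[C@H]1COC(C)(C)O1 | intermediate
21 | methyl (2E,6Z,8S)-2-[(4S)-2,2-dimethyl-1,3-dioxolan-4-yl]-8-hydroxy-6-methyldeca-2,6,9-trienoate | C=C[C@H](O)/C=C(/C)CC/C=C(/C(=O)OC)[C@H]1COC(C)(C)O1 | intermediate
22 | 2-(bromomethyl)prop-2-enoic acid | OC(=O)C(=C)CBr | starting material
23 | methyl (2E,6Z,8S)-8-{[2-(bromomethyl)prop-2-enoyl]oxy}-2-[(4S)-2,2-dimethyl-1,3-dioxolan-4-yl]-6-methyldeca-2,6,9-trienoate | C=C[C@H](OC(=O)C(=C)CBr)/C=C(/C)CC/C=C(/C(=O)OC)[C@H]1COC(C)(C)O1 | intermediate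
24 | methyl (2E,6Z)-7-[(2R)-4-(bromomethyl)-5-oxo-2,5-dihydrofuran-2-yl]-2-[(4S)-2,2-dimethyl-1,3-dioxolan-4-yl]-6-methylhepta-2,6-dienoate | O=C1O[C@H](/C=C(/C)CC/C=C(/C(=O)OC)[C@H]2COC(C)(C)O2)C=C1CBr | intermediate
25 | methyl (2E,6Z)-7-[(2R)-4-(bromomethyl)-5-oxo-2,5-dihydrofuran-2-yl]-2-[(1S)-1,2-dihydroxyethyl]-6-methylhepta-2,6-dienoate | O=C1O[C@H](/C=C(/C)CC/C=C(/C(=O)OC)[C@H](O)CO)C=C1CBr | intermediate
26 | methyl (2E,6Z)-2-[(1S)-1,2-bis(triethylsilyloxy)ethyl]-7-[(2R)-4-(bromomethyl)-5-oxo-2,5-dihydrofuran-2-yl]-6-methylhepta-2,6-dienoate | O=C1O[C@H](/C=C(/C)CC/C=C(/C(=O)OC)[C@H](O[Si](CC)(CC)CC)CO[Si](CC)(CC)CC)C=C1CBr | intermediate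
27 | methyl (2E,6Z)-7-[(2R)-4-(bromomethyl)-5-oxo-2,5-dihydrofuran-2-yl]-2-[(1S)-2-hydroxy-1-(triethylsilyloxy)ethyl]-6-methylhepta-2,6-dienoate (not isolated) | O=C1O[C@H](/C=C(/C)CC/C=C(/C(=O)OC)[C@H](O[Si](CC)(CC)CC)CO)C=C1CBr | intermediate
28 | methyl (2E,6Z)-7-[(2R)-4-(bromomethyl)-5-oxo-2,5-dihydrofuran-2-yl]-6-methyl-2-[(1S)-2-oxo-1-(triethylsilyloxy)ethyl]hepta-2,6-dienoate | O=C1O[C@H](/C=C(/C)CC/C=C(/C(=O)OC)[C@H](O[Si](CC)(CC)CC)C=O)C=C1CBr | intermediate
29 | allylchromium dichloride from 28, CH2CrCl2 in place of CH2Br (not isolated) | O=C1O[C@H](/C=C(/C)CC/C=C(/C(=O)OC)[C@H](O[Si](CC)(CC)CC)C=O)C=C1C[Cr](Cl)Cl | intermediate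
30 | methyl (1(10)E,4Z,6R,7R,8R,9S)-8α-hydroxy-12-oxo-9α-(triethylsilyloxy)-6α,12-epoxygermacra-1(10),4,11(13)-trien-14-oate | C=C1C(=O)O[C@@H]2/C=C(/C)CC/C=C(/C(=O)OC)[C@H](O[Si](CC)(CC)CC)[C@H](O)[C@@H]12 | intermediate
31 | methyl (1(10)E,4Z,6R,7S,9S)-8,12-dioxo-9α-(triethylsilyloxy)-6α,12-epoxygermacra-1(10),4,11(13)-trien-14-oate | C=C1C(=O)O[C@@H]2/C=C(/C)CC/C=C(/C(=O)OC)[C@H](O[Si](CC)(CC)CC)C(=O)[C@@H]12 | intermediate
32 | methyl (1(10)E,4Z,6R,7R,8S,9S)-8β-hydroxy-12-oxo-9α-(triethylsilyloxy)-6α,12-epoxygermacra-1(10),4,11(13)-trien-14-oate | C=C1C(=O)O[C@@H]2/C=C(/C)CC/C=C(/C(=O)OC)[C@H](O[Si](CC)(CC)CC)[C@@H](O)[C@@H]12 | intermediate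
33 | mixed anhydride of 3 with 2,4,6-trichlorobenzoic acid (not isolated) | O=C(OC(=O)c1c(Cl)cc(Cl)cc1Cl)[C@@]1(C)O[C@@H]1C | intermediate
34 | methyl (1(10)E,4Z,6R,7S,8S,9S)-8β-{[(2S,3R)-2,3-dimethyloxiran-2-yl]carbonyloxy}-12-oxo-9α-(triethylsilyloxy)-6α,12-epoxygermacra-1(10),4,11(13)-trien-14-oate | C=C1C(=O)O[C@@H]2/C=C(/C)CC/C=C(/C(=O)OC)[C@H](O[Si](CC)(CC)CC)[C@@H](OC(=O)[C@@]3(C)O[C@@H]3C)[C@@H]12 | intermediate
35 | methyl (1(10)E,4Z,6R,7S,8S,9S)-8β-{[(2S,3R)-2,3-dimethyloxiran-2-yl]carbonyloxy}-9α-hydroxy-12-oxo-6α,12-epoxygermacra-1(10),4,11(13)-trien-14-oate | C=C1C(=O)O[C@@H]2/C=C(/C)CC/C=C(/C(=O)OC)[C@H](O)[C@@H](OC(=O)[C@@]3(C)O[C@@H]3C)[C@@H]12 | intermediate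
36 | mixed anhydride of 10 with 2,4,6-trichlorobenzoic acid (not isolated) | O=C(OC(=O)c1c(Cl)cc(Cl)cc1Cl)[C@H](C)[C@H](C)O[Si](CC)(CC)CC | intermediate
37 | methyl (1(10)E,4Z,6R,7S,8S,9S)-8β-{[(2S,3R)-2,3-dimethyloxiran-2-yl]carbonyloxy}-9α-{[(2R,3S)-2-methyl-3-(triethylsilyloxy)butanoyl]oxy}-12-oxo-6α,12-epoxygermacra-1(10),4,11(13)-trien-14-oate | C=C1C(=O)O[C@@H]2/C=C(/C)CC/C=C(/C(=O)OC)[C@H](OC(=O)[C@H](C)[C@H](C)O[Si](CC)(CC)CC)[C@@H](OC(=O)[C@@]3(C)O[C@@H]3C)[C@@H]12 | intermediate
38 | CNP0135583.2 | C=C1C(=O)O[C@@H]2/C=C(/C)CC/C=C(/C(=O)OC)[C@H](OC(=O)[C@H](C)[C@H](C)O)[C@@H](OC(=O)[C@@]3(C)O[C@@H]3C)[C@@H]12 | target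

**Step count**

Total: 24 steps. Longest linear sequence: 19 steps (steps 6 to 24, from neryl acetate 11).

**Steps most likely to fail**

1. Step 18. What may go wrong: the allylchromium is protonated or couples between molecules faster than the ten-membered ring closes, or the ring closes on the butenolide face syn to C5. The fallback sets out from 28. Pd(PPh3)4 (zerovalent palladium, catalytic) and (Bu3Sn)2 in THF turn the allylic bromide into the allylstannane methyl (2E,6Z)-6-methyl-2-[(1S)-2-oxo-1-(triethylsilyloxy)ethyl]-7-{(2R)-5-oxo-4-[(tributylstannyl)methyl]-2,5-dihydrofuran-2-yl}hepta-2,6-dienoate F1. F1 has no reducing metal present and is cyclised at very high dilution with BF3·OEt2 in CH2Cl2 at −78 °C, by a Lewis-acid-promoted SE2′ addition through an open transition state. The route is rejoined at 30; an 8β epimer, if formed, is 32 and is taken on from step 21.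

2. Step 20. What may go wrong: hydride delivery to the wrong face of the ketone, conjugate reduction of the methylene lactone, or enolisation of 31 towards C7 with migration of the exocyclic double bond. The fallback sets out from 30 and leaves out 31 and 32. Mitsunobu esterification of the 8α-alcohol with acid 3 (PPh3, diisopropyl azodicarboxylate, toluene, 0 → 25 °C) forms the C8–O ester bond with inversion and comes back to the route at 34. No new compound is made (F0).

3. Step 14. What may go wrong: the allylic bromide alkylates or degrades the ruthenium carbene, or the doubly allylic ester rearranges before the slow ring closure onto the acrylate. The fallback sets out from 21, which is esterified (DCC, DMAP) with 2-({[tert-butyl(dimethyl)silyl]oxy}methyl)prop-2-enoic acid to methyl (2E,6Z,8S)-8-{[2-({[tert-butyl(dimethyl)silyl]oxy}methyl)prop-2-enoyl]oxy}-2-[(4S)-2,2-dimethyl-1,3-dioxolan-4-yl]-6-methyldeca-2,6,9-trienoate F2. Metathesis as in step 14 gives methyl (2E,6Z)-7-[(2R)-4-({[tert-butyl(dimethyl)silyl]oxy}methyl)-5-oxo-2,5-dihydrofuran-2-yl]-2-[(4S)-2,2-dimethyl-1,3-dioxolan-4-yl]-6-methylhepta-2,6-dienoate F3. HF·pyridine in THF/pyridine gives methyl (2E,6Z)-2-[(4S)-2,2-dimethyl-1,3-dioxolan-4-yl]-7-[(2R)-4-(hydroxymethyl)-5-oxo-2,5-dihydrofuran-2-yl]-6-methylhepta-2,6-dienoate F4. CBr4/PPh3 (Appel reaction) then gives bromide 24, where the route is rejoined.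

**Further compounds**

F1 | step 18 | methyl (2E,6Z)-6-methyl-2-[(1S)-2-oxo-1-(triethylsilyloxy)ethyl]-7-{(2R)-5-oxo-4-[(tributylstannyl)methyl]-2,5-dihydrofuran-2-yl}hepta-2,6-dienoate | O=C1O[C@H](/C=C(/C)CC/C=C(/C(=O)OC)[C@H](O[Si](CC)(CC)CC)C=O)C=C1C[Sn](CCCC)(CCCC)CCCC
F0 | step 20 | none | none
F2 | step 14 | methyl (2E,6Z,8S)-8-{[2-({[tert-butyl(dimethyl)silyl]oxy}methyl)prop-2-enoyl]oxy}-2-[(4S)-2,2-dimethyl-1,3-dioxolan-4-yl]-6-methyldeca-2,6,9-trienoate | C=C[C@H](OC(=O)C(=C)CO[Si](C)(C)C(C)(C)C)/C=C(/C)CC/C=C(/C(=O)OC)[C@H]1COC(C)(C)O1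
F3 | step 14 | methyl (2E,6Z)-7-[(2R)-4-({[tert-butyl(dimethyl)silyl]oxy}methyl)-5-oxo-2,5-dihydrofuran-2-yl]-2-[(4S)-2,2-dimethyl-1,3-dioxolan-4-yl]-6-methylhepta-2,6-dienoate | O=C1O[C@H](/C=C(/C)CC/C=C(/C(=O)OC)[C@H]2COC(C)(C)O2)C=C1CO[Si](C)(C)C(C)(C)C
F4 | step 14 | methyl (2E,6Z)-2-[(4S)-2,2-dimethyl-1,3-dioxolan-4-yl]-7-[(2R)-4-(hydroxymethyl)-5-oxo-2,5-dihydrofuran-2-yl]-6-methylhepta-2,6-dienoate | O=C1O[C@H](/C=C(/C)CC/C=C(/C(=O)OC)[C@H]2COC(C)(C)O2)C=C1CO
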